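**Retrosynthetic overview**

1. Locants, kept for all intermediates: ring A = C1 (CH–CH3), C2 (C=O), C3, C4, C4a (H), C8a (CH3); ring B = C4a, C5 (CH3 and the C11H2–O arm), C6 (CH–CH3), C7, C8, C8a. The route rests on ring B: C5 with its C11 oxymethyl arm next to C6 is the 4-position of a prochiral 4-methyl-4-(acyloxymethyl)cyclohexa-2,5-dienone (carbonyl at C8), whose two enone halves are enantiotopic and whose arm can reach C6.
2. Disconnections, last to first: C11–O aryl ether (isofraxidin); C1–CH3 (enolate methylation); ring A by C3–C4 aldol condensation; C8a–C1 and C4a–C4 by enolate propargylation and vinyl conjugate addition on a C8a-methyl enone; the C8 oxygen is removed once it has served these steps.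
3. C6–CH3 and the C5/C6 stereocentres: intramolecular Michael addition of a phenylsulfonylacetate tethered through O11, which desymmetrises the dienone and closes a temporary cis-fused lactone; CO2 and PhSO2 are then removed.
4. All ring B carbons and C11 come from benzoic acid (Birch reductive methylation creates C5 with its methyl; the carboxyl carbon becomes C11).
5. Ring order: ring B (from the arene), temporary lactone (key step), ring A (aldol).

Key step: step 5

Remark (assumption): the quinine-derived thiourea is taken to select the enone half that leads to the (5S,6R) lactone 9; the sense has to be confirmed on a first run, and the quinidine-derived pseudoenantiomer of the same catalyst class is used if it proves opposite. Centres that do not persist (the sulfonyl-bearing carbon, the C8 carbinol, the ozonide carbon, the aldol carbinol) are carried as mixtures.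

**Route**

Step 1
Reactants: 1 benzoic acid; 2 iodomethane
Product: 4 1-methylcyclohexa-2,5-diene-1-carboxylic acid, via dilithium dienediolate 3 (not isolated)
Conditions: Li, NH3(l)/THF, −78 °C; then MeI; aq. HCl work-up
Reagents that add atoms: iodomethane 2, CI
Why: Birch reduction of the benzoate gives the cross-conjugated dianion, which is methylated at the carboxyl-bearing carbon (Birch reductive alkylation), so the quaternary carbon that becomes C5 and the 1,4-diene arise in one operation.

Step 2
Reactants: 4 1-methylcyclohexa-2,5-diene-1-carboxylic acid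
Product: 5 (1-methylcyclohexa-2,5-dien-1-yl)methanol
Conditions: LiAlH4, THF, 0 °C → rt
Reagents that add atoms: none
Why: Hydride reduction of the carboxylic acid by LiAlH4 gives the primary alcohol (the future C11–OH), and the unconjugated diene is inert to hydride.

Step 3
Reactants: 5 (1-methylcyclohexa-2,5-dien-1-yl)methanol; 6 (phenylsulfonyl)acetic acid
Product: 7 (1-methylcyclohexa-2,5-dien-1-yl)methyl (phenylsulfonyl)acetate
Conditions: DCC, DMAP (cat.), CH2Cl2, 0 °C → rt
Reagents that add atoms: (phenylsulfonyl)acetic acid 6, O=C(O)CS(=O)(=O)c1ccccc1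
Why: Steglich esterification (carbodiimide activation, DMAP acyl transfer) acylates the hindered primary alcohol and so attaches the pronucleophile through the future O11.

Step 4
Reactants: 7 (1-methylcyclohexa-2,5-dien-1-yl)methyl (phenylsulfonyl)acetate
Product: 8 (1-methyl-4-oxocyclohexa-2,5-dien-1-yl)methyl (phenylsulfonyl)acetate
Conditions: Rh2(cap)4 (1 mol %, cap = caprolactamate), t-BuOOH (70% aq.), ClCH2CH2Cl, 40 °C, no base
Reagents that add atoms: tert-butyl hydroperoxide, CC(C)(C)OO
Why: Allylic oxidation by the tert-butylperoxyl radical chain attacks the doubly allylic CH2, by far the weakest and most electron-rich C–H bond, and converts it into the carbonyl of the cross-conjugated dienone; the electron-poor sulfonylacetate CH2 is not abstracted and, with no base present, does not cyclise.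

Step 5
Reactants: 8 (1-methyl-4-oxocyclohexa-2,5-dien-1-yl)methyl (phenylsulfonyl)acetate
Product: 9 cis-fused lactone enone (5S,6R)
Conditions: 1-[3,5-bis(trifluoromethyl)phenyl]-3-[(8S,9S)-6'-methoxycinchonan-9-yl]thiourea (10 mol %), PhMe, 0 °C
Reagents that add atoms: none
Why: The quinuclidine nitrogen of the catalyst deprotonates the sulfonylacetate CH2 while the thiourea hydrogen-bonds the dienone carbonyl, and the carbanion adds to C6, one of the two enantiotopic enone beta-carbons; this is an intramolecular Michael addition of the type established for organocatalytic desymmetrisation of 4,4-disubstituted cyclohexadienones carrying tethered stabilised carbanions. The lactone ring closes in the 6-exo-trig mode. C5 becomes stereogenic and C6 is created in the same event, both fixed by the catalyst's choice of alkene, while their cis relation is imposed by the three-atom ester tether (C11, O, C=O), which can only deliver the carbon on the face of the oxymethyl arm. The sulfonyl-bearing carbon stays acidic and its configuration does not matter. The step needs selection between enantiotopic groups and a single addition: the tether is consumed in the first cyclisation so the second enone cannot react, and the uncatalysed background reaction is suppressed by low temperature and the absence of any other base.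

Step 6
Reactants: 9 cis-fused lactone enone
Product: 10 lactone allylic alcohol (C8 epimers)
Conditions: NaBH4, CeCl3·7H2O, MeOH, −78 → −40 °C
Reagents that add atoms: none
Why: Luche reduction delivers hydride 1,2 to the enone, which masks it as an allylic alcohol before the basic and electron-transfer steps (no retro-Michael, no vinylogous retro-aldol, no enone reduction), and the deprotonated sulfonyl lactone is not reduced.

Step 7
Reactants: 10 lactone allylic alcohol
Product: 12 diol sulfone (C6–CH2SO2Ph), via lithium carboxylate 11 (not isolated)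
Conditions: LiOH·H2O (1.5 equiv), THF/H2O, rt; then DMSO, 110 °C
Reagents that add atoms: none
Why: Saponification opens the activated lactone and the alpha-sulfonyl carboxylate then loses CO2 on heating in DMSO (decarboxylation through the sulfonyl-stabilised carbanion, protonated by water), leaving C6–CH2SO2Ph and the free C11 hydroxyl without touching C5 or C6.

Step 8
Reactants: 12 diol sulfone
Product: 13 (4R,5R)-4-(hydroxymethyl)-4,5-dimethylcyclohex-2-en-1-ol (C1 epimers)
Conditions: Na(Hg) (6%), Na2HPO4, MeOH/THF, −20 °C → rt
Reagents that add atoms: none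
Why: Reductive desulfonylation by electron transfer from Na(Hg) cleaves the alkyl–sulfur bond and turns CH2SO2Ph into the C6 methyl; the allylic alcohol and the isolated alkene are inert, which an enone would not be.

Step 9
Reactants: 13 (4R,5R)-4-(hydroxymethyl)-4,5-dimethylcyclohex-2-en-1-ol
Product: 14 (4R,5R)-4-(hydroxymethyl)-4,5-dimethylcyclohex-2-en-1-one
Conditions: MnO2 (activated), CH2Cl2, rt
Reagents that add atoms: none
Why: MnO2 oxidises only the allylic secondary alcohol, so the enone is restored and the neopentyl primary alcohol is left.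

Step 10
Reactants: 14 (4R,5R)-4-(hydroxymethyl)-4,5-dimethylcyclohex-2-en-1-one
Product: 15 (4R,5R)-4-[(benzyloxy)methyl]-4,5-dimethylcyclohex-2-en-1-one
Conditions: BnOC(=NH)CCl3, TfOH (cat.), CH2Cl2/cyclohexane, 0 °C → rt
Reagents that add atoms: benzyl 2,2,2-trichloroacetimidate, ClC(Cl)(Cl)C(=N)OCc1ccccc1
Why: Acid-catalysed benzylation by the trichloroacetimidate avoids an alkoxide (which could expel formaldehyde from the gamma-hydroxymethyl enone by vinylogous retro-aldol) and installs an ether that lasts until the final hydrogenation.

Step 11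
Reactants: 15 (4R,5R)-4-[(benzyloxy)methyl]-4,5-dimethylcyclohex-2-en-1-one
Product: 16 (4R,5R)-4-[(benzyloxy)methyl]-2-iodo-4,5-dimethylcyclohex-2-en-1-one
Conditions: I2, pyridine, CH2Cl2, 0 °C → rt
Reagents that add atoms: iodine, [I][I]
Why: Alpha-iodination of the enone by addition–elimination: pyridine adds reversibly to the beta-carbon, the enolate is iodinated and pyridine is expelled, which places iodine on C8a.

Step 12
Reactants: 16 (4R,5R)-4-[(benzyloxy)methyl]-2-iodo-4,5-dimethylcyclohex-2-en-1-one; 17 tetramethylstannane
Product: 18 (4R,5R)-4-[(benzyloxy)methyl]-2,4,5-trimethylcyclohex-2-en-1-one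
Conditions: Me4Sn, Pd(PhCN)2Cl2 (5 mol %), AsPh3, CuI, NMP, 80 °C
Reagents that add atoms: tetramethylstannane 17, C[Sn](C)(C)C
Why: Stille cross-coupling of the alpha-iodoenone (oxidative addition, tin-to-palladium methyl transfer assisted by CuI, reductive elimination) puts the future angular methyl on C8a.

Step 13
Reactants: 18 (4R,5R)-4-[(benzyloxy)methyl]-2,4,5-trimethylcyclohex-2-en-1-one; 19 vinylmagnesium bromide
Product: 20 trimethylsilyl enol ether of the C4a-vinyl ketone
Conditions: CH2=CHMgBr, CuBr·SMe2 (20 mol %), TMSCl, HMPA, THF, −78 → −40 °C; Et3N, then NaHCO3 work-up, used crude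
Reagents that add atoms: vinylmagnesium bromide 19, C=C[Mg]Br; chlorotrimethylsilane, C[Si](C)(C)Cl
Why: CuBr·SMe2-catalysed conjugate addition of the vinyl nucleophile, accelerated by TMSCl/HMPA, forms the C4a–C4 bond and traps the enolate regiospecifically as its silyl ether; the vinyl group should enter the face that carries only the C5 methyl, anti to both the C11 arm on C5 and the C6 methyl, which sets C4a with its hydrogen cis to the arm.

Step 14
Reactants: 20 trimethylsilyl enol ether; 21 3-bromo-1-(trimethylsilyl)prop-1-yne
Product: 23 C8 ketone carrying CH3 and CH2C≡CSiMe3 on C8a, via lithium enolate 22 (not isolated)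
Conditions: MeLi, THF, 0 °C; then HMPA, TMSC≡CCH2Br, −78 °C → rt
Reagents that add atoms: 3-bromo-1-(trimethylsilyl)prop-1-yne 21, BrCC#C[Si](C)(C)C
Why: MeLi cleaves the silyl enol ether to the regiodefined lithium enolate, which undergoes SN2 alkylation at C8a by the propargylic bromide on the face anti to the adjacent vinyl group, so the quaternary C8a should form with its methyl trans to the C4a hydrogen.

Step 15
Reactants: 23 C8 ketone
Product: 24 C8 alcohol (epimers)
Conditions: LiAlH4, THF, 0 °C → rt
Reagents that add atoms: none
Why: Hydride reduction by LiAlH4 converts the hindered C8 ketone into the alcohol (configuration irrelevant) without touching the silylalkyne, the vinyl group or the benzyl ether.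

Step 16
Reactants: 24 C8 alcohol; 2 iodomethane
Product: 26 C8 S-methyl xanthate, via sodium xanthate salt 25 (not isolated)
Conditions: NaH, imidazole (cat.), THF, 0 °C → rt; CS2; then MeI
Reagents that add atoms: carbon disulfide, S=C=S; iodomethane 2, CI
Why: Xanthate formation: the sodium alkoxide adds to CS2 and the dithiocarbonate salt is S-methylated, giving the radical precursor for deoxygenation.

Step 17
Reactants: 26 C8 S-methyl xanthate
Product: 28 terminal alkyne (C8 deoxygenated), via silylalkyne 27 (not isolated)
Conditions: Bu3SnH, AIBN (cat.), PhMe, 110 °C; then K2CO3 (cat.), MeOH, rt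
Reagents that add atoms: none
Why: Barton–McCombie deoxygenation: the stannyl radical adds to the thiocarbonyl, the C8–O bond fragments, and the secondary C8 radical (only 4-exo or 5-endo cyclisations onto the alkyne or alkene are open, both slow) takes hydrogen from Bu3SnH, after which methanolic carbonate removes the alkyne silyl group.

Step 18
Reactants: 28 terminal alkyne
Product: 30 alkynyl aldehyde (C4 formyl on C4a), via secondary ozonide 29 (not isolated)
Conditions: O3 (limiting), CH2Cl2, −78 °C; then Me2S, −78 °C → rt
Reagents that add atoms: ozone, [O-][O+]=O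
Why: Ozonolysis with reductive work-up cleaves the monosubstituted alkene, which reacts with ozone far faster than the terminal alkyne, to the C4 aldehyde; it is placed before alkyne hydration because the 1,6-enyne would otherwise cycloisomerise on the gold catalyst.

Step 19
Reactants: 30 alkynyl aldehyde
Product: 31 keto aldehyde (C8a acetonyl, C4a formyl)
Conditions: Ph3PAuNTf2 (2 mol %), 1,4-dioxane/H2O, 60 °C
Reagents that add atoms: water, O
Why: Ph3PAuNTf2-catalysed Markovnikov hydration of the terminal alkyne gives the methyl ketone (C2 carbonyl, C3 methyl) under near-neutral conditions that do not enolise the hindered aldehyde.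

Step 20
Reactants: 31 keto aldehyde
Product: 33 trans-fused enone (C2=O with C3=C4), via aldol adduct 32 (not isolated)
Conditions: piperidine (0.3 equiv), AcOH (0.3 equiv), PhMe, 80 °C
Reagents that add atoms: none
Why: Intramolecular aldol condensation: the methyl ketone reacts through its C3 enamine or enol at the C4 aldehyde in the only feasible ring size (six, ring A) and the aldol loses water to the conjugated enone; the buffered amine salt is chosen so that neither the aldehyde alpha-carbon nor the later gamma-carbon (both C4a) is epimerised.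

Step 21
Reactants: 33 trans-fused enone; 2 iodomethane
Product: 35 C1-methyl enone (C1 epimers), via lithium dienolate 34 (not isolated)
Conditions: LiN(iPr)2, THF, −78 °C; then MeI, DMPU, −78 → −30 °C
Reagents that add atoms: iodomethane 2, CI
Why: Kinetic deprotonation removes the alpha-prime proton at C1 (cross-conjugated dienolate; the gamma-hydrogen on C4a is tertiary and slower) and the enolate is C-methylated there, the C1 configuration being left to the next step.

Step 22
Reactants: 35 C1-methyl enone
Product: 37 (1R,4aR,5R,6R,8aS)-5-(hydroxymethyl)-1,5,6,8a-tetramethyloctahydronaphthalen-2(1H)-one, via C1-epimeric hydroxy ketone 36 (not isolated)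
Conditions: H2 (1 atm), Pd/C (10%), EtOH/EtOAc, rt; filter; then NaOMe (cat.), MeOH, rt
Reagents that add atoms: none
Why: Catalytic hydrogenation saturates C3=C4 and hydrogenolyses the benzyl ether in one operation, and methoxide-mediated epimerisation then brings the only enolisable stereocentre, C1, to the more stable equatorial methyl cis to the angular C8a methyl, as the target requires (C4a is no longer activated and keeps its configuration).

Step 23
Reactants: 37 hydroxy ketone; 38 isofraxidin
Product: 39 target CNP0225022.1
Conditions: PPh3, DIAD, THF (about 3 M), ultrasound, rt → 40 °C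
Reagents that add atoms: isofraxidin 38, COc1cc2ccc(=O)oc2c(OC)c1O
Why: Mitsunobu etherification: the acidic coumarin phenol protonates the betaine and its phenoxide displaces the oxyphosphonium group at the primary C11 in an SN2 step; high concentration and sonication are used because the neopentyl position is slow, and no stereocentre is involved.

**Compound list**

1 | benzoic acid | O=C(O)c1ccccc1 | starting material
2 | iodomethane | CI | starting material
3 | dilithium dienediolate (dianion of 1,4-dihydrobenzoic acid) | [Li+].[Li+].[O-]C([O-])=C1C=CCC=C1 | intermediate (not isolated)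
4 | 1-methylcyclohexa-2,5-diene-1-carboxylic acid | CC1(C(=O)O)C=CCC=C1 | intermediate
5 | (1-methylcyclohexa-2,5-dien-1-yl)methanol | CC1(CO)C=CCC=C1 | intermediate
6 | (phenylsulfonyl)acetic acid | O=C(O)CS(=O)(=O)c1ccccc1 | starting material
7 | (1-methylcyclohexa-2,5-dien-1-yl)methyl (phenylsulfonyl)acetate | CC1(COC(=O)CS(=O)(=O)c2ccccc2)C=CCC=C1 | intermediate
8 | (1-methyl-4-oxocyclohexa-2,5-dien-1-yl)methyl (phenylsulfonyl)acetate, key-step precursor | O=C1C=CC(C)(COC(=O)CS(=O)(=O)c2ccccc2)C=C1 | intermediate
9 | cis-fused lactone enone, (4aR,8aS)-8a-methyl-4-(phenylsulfonyl)-4a,5-dihydro-1H-isochromene-3,6(4H,8aH)-dione (route locants 5S,6R; sulfonyl carbon unassigned) | O=C1OC[C@@]2(C)C=CC(=O)C[C@H]2C1S(=O)(=O)c1ccccc1 | intermediate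
10 | lactone allylic alcohol: 9 with C8–OH in place of C8=O (C8 and sulfonyl carbon unassigned) | O=C1OC[C@@]2(C)C=CC(O)C[C@H]2C1S(=O)(=O)c1ccccc1 | intermediate
11 | lithium carboxylate from lactone opening: C6 bears CH(SO2Ph)CO2Li, C5 bears CH3 and CH2OH (cis to the C6 side chain), C8–OH | OC[C@@]1(C)C=CC(O)C[C@H]1C(C(=O)[O-])S(=O)(=O)c1ccccc1.[Li+] | intermediate (not isolated)
12 | (4S,5R)-4-(hydroxymethyl)-4-methyl-5-[(phenylsulfonyl)methyl]cyclohex-2-en-1-ol (C1 epimers) | OC[C@@]1(C)C=CC(O)C[C@H]1CS(=O)(=O)c1ccccc1 | intermediate
13 | (4R,5R)-4-(hydroxymethyl)-4,5-dimethylcyclohex-2-en-1-ol (C1 epimers; CH2OH and 5-CH3 cis) | OC[C@@]1(C)C=CC(O)C[C@H]1C | intermediate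
14 | (4R,5R)-4-(hydroxymethyl)-4,5-dimethylcyclohex-2-en-1-one | OC[C@@]1(C)C=CC(=O)C[C@H]1C | intermediate
15 | (4R,5R)-4-[(benzyloxy)methyl]-4,5-dimethylcyclohex-2-en-1-one | c1ccccc1COC[C@@]1(C)C=CC(=O)C[C@H]1C | intermediate
16 | (4R,5R)-4-[(benzyloxy)methyl]-2-iodo-4,5-dimethylcyclohex-2-en-1-one | c1ccccc1COC[C@@]1(C)C=C(I)C(=O)C[C@H]1C | intermediate
17 | tetramethylstannane | C[Sn](C)(C)C | starting material
18 | (4R,5R)-4-[(benzyloxy)methyl]-2,4,5-trimethylcyclohex-2-en-1-one | c1ccccc1COC[C@@]1(C)C=C(C)C(=O)C[C@H]1C | intermediate
19 | vinylmagnesium bromide | C=C[Mg]Br | starting material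
20 | trimethylsilyl enol ether (C8–OSiMe3, C8=C8a–CH3); C4a vinyl trans to the C11 benzyloxymethyl arm and to the C6 methyl | c1ccccc1COC[C@@]1(C)[C@H](C=C)C(C)=C(O[Si](C)(C)C)C[C@H]1C | intermediate
21 | 3-bromo-1-(trimethylsilyl)prop-1-yne | BrCC#C[Si](C)(C)C | starting material
22 | lithium enolate corresponding to 20 | c1ccccc1COC[C@@]1(C)[C@H](C=C)C(C)=C([O-])C[C@H]1C.[Li+] | intermediate (not isolated)
23 | C8 ketone; C8a bears CH3 and CH2C≡CSiMe3 (propargyl trans to the C4a vinyl); C5 CH3 and CH2OBn; C6 CH3 cis to CH2OBn | c1ccccc1COC[C@@]1(C)[C@H](C=C)[C@@](C)(CC#C[Si](C)(C)C)C(=O)C[C@H]1C | intermediate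
24 | C8 alcohol from 23 (C8 epimers) | c1ccccc1COC[C@@]1(C)[C@H](C=C)[C@@](C)(CC#C[Si](C)(C)C)C(O)C[C@H]1C | intermediate
25 | sodium O-(C8) dithiocarbonate of 24 | c1ccccc1COC[C@@]1(C)[C@H](C=C)[C@@](C)(CC#C[Si](C)(C)C)C(OC(=S)[S-])C[C@H]1C.[Na+] | intermediate (not isolated)
26 | O-(C8) S-methyl xanthate of 24 | c1ccccc1COC[C@@]1(C)[C@H](C=C)[C@@](C)(CC#C[Si](C)(C)C)C(OC(=S)SC)C[C@H]1C | intermediate
27 | C8-deoxygenated silylalkyne | c1ccccc1COC[C@@]1(C)[C@H](C=C)[C@@](C)(CC#C[Si](C)(C)C)CC[C@H]1C | intermediate (not isolated)
28 | C8-deoxygenated terminal alkyne: cyclohexane with C5 (CH3, CH2OBn), C6 CH3, C4a vinyl, C8a (CH3, propargyl) | c1ccccc1COC[C@@]1(C)[C@H](C=C)[C@@](C)(CC#C)CC[C@H]1C | intermediate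
29 | secondary ozonide (1,2,4-trioxolan-3-yl group on C4a) | c1ccccc1COC[C@@]1(C)[C@H](C2OCOO2)[C@@](C)(CC#C)CC[C@H]1C | intermediate (not isolated)
30 | alkynyl aldehyde (C4a–CHO trans to the C8a propargyl group) | c1ccccc1COC[C@@]1(C)[C@H](C=O)[C@@](C)(CC#C)CC[C@H]1C | intermediate
31 | keto aldehyde (C8a–CH2COCH3, C4a–CHO) | c1ccccc1COC[C@@]1(C)[C@H](C=O)[C@@](C)(CC(C)=O)CC[C@H]1C | intermediate
32 | aldol adduct: trans-decalin with C2 ketone and C4 hydroxyl (C4 unassigned) | c1ccccc1COC[C@@]1(C)[C@@H]2C(O)CC(=O)C[C@@]2(C)CC[C@H]1C | intermediate (not isolated)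
33 | trans-fused enone: 5-[(benzyloxy)methyl]-5,6,8a-trimethyl-4a,5,6,7,8,8a-hexahydronaphthalen-2(1H)-one, (4aR,5R,6R,8aR) by route locants | c1ccccc1COC[C@@]1(C)[C@@H]2C=CC(=O)C[C@@]2(C)CC[C@H]1C | intermediate
34 | lithium cross-conjugated dienolate of 33 (C1=C2–OLi, C3=C4) | c1ccccc1COC[C@@]1(C)[C@@H]2C=CC([O-])=C[C@@]2(C)CC[C@H]1C.[Li+] | intermediate (not isolated)
35 | C1-methyl enone (C1 epimers) | c1ccccc1COC[C@@]1(C)[C@@H]2C=CC(=O)C(C)[C@@]2(C)CC[C@H]1C | intermediate
36 | saturated hydroxy ketone, C1 epimers | OC[C@@]1(C)[C@@H]2CCC(=O)C(C)[C@@]2(C)CC[C@H]1C | intermediate (not isolated)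
37 | (1R,4aR,5R,6R,8aS)-5-(hydroxymethyl)-1,5,6,8a-tetramethyloctahydronaphthalen-2(1H)-one | OC[C@@]1(C)[C@@H]2CCC(=O)[C@H](C)[C@@]2(C)CC[C@H]1C | intermediate
38 | isofraxidin (7-hydroxy-6,8-dimethoxy-2H-chromen-2-one) | COc1cc2ccc(=O)oc2c(OC)c1O | starting material
39 | CNP0225022.1: 6,8-dimethoxy-7-{[(1R,2R,4aS,5R,8aR)-1,2,4a,5-tetramethyl-6-oxodecahydronaphthalen-1-yl]methoxy}-2H-chromen-2-one | COc1cc2ccc(=O)oc2c(OC)c1OC[C@@]1(C)[C@@H]2CCC(=O)[C@H](C)[C@@]2(C)CC[C@H]1C | target

**Totals**

Total step count: 23. Longest linear sequence: 23 steps (from benzoic acid 1; all other numbered starting materials are purchased).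

**Steps most likely to fail**

Step 5. The catalyst may discriminate poorly between the two enantiotopic enone halves, or a racemic background cyclisation may run beside the catalysed one, so that 9 is formed with insufficient enantiomeric purity. The fallback sets out from 8 and changes from asymmetric catalysis to resolution. The lactone is closed with an achiral base (DBU, CH2Cl2, 0 °C), which gives 9 together with its mirror image, the enantiomeric lactone F1. The two are separated by preparative chromatography on a chiral stationary phase (amylose carbamate phase, supercritical CO2/MeOH). The route is rejoined at 9.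

Step 14. The alkylation of the tetrasubstituted enolate may take place on the wrong face: the C11 arm on C5 is 1,3 to C8a and can shield the face that the adjacent vinyl group leaves open, which would put the propargyl group cis to vinyl. The fallback sets out from 15 (steps 11 and 12 are skipped) and reverses the order in which the two C8a substituents are introduced. Conjugate addition of CH2=CHMgBr 19 under the conditions of step 13 gives the C8a-unsubstituted silyl enol ether F2. MeLi followed by bromide 21 gives the C8a-monosubstituted propargyl ketone F3, whose C8a configuration is immaterial. Equilibrating silylation (TMSCl, NaI, Et3N, MeCN, rt) gives the more substituted silyl enol ether F4. MeLi followed by MeI 2 then methylates C8a. The last electrophile is now the methyl group, so the same facial preference that spoils step 14 would place CH3 cis to vinyl and leave the propargyl group trans. The route is rejoined at 23.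

Step 23. The SN2 displacement at the neopentyl C11 by a phenol flanked by two methoxy groups may be too slow, so that the oxyphosphonium intermediate is diverted to alkylation of the hydrazide or simply persists. The fallback sets out from 37 and changes from redox condensation to alkylation of a phenoxide with a preformed sulfonate. Tf2O and 2,6-lutidine in CH2Cl2 at −40 °C give the neopentyl triflate F5, which has no beta-hydrogen on C5 and so cannot eliminate. The caesium phenoxide of isofraxidin 38 (Cs2CO3, DMF, rt → 50 °C) then displaces the triflate. The route is rejoined at 39.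

Further compounds
F1 | step 5 | enantiomeric lactone, (4aS,8aR)-8a-methyl-4-(phenylsulfonyl)-4a,5-dihydro-1H-isochromene-3,6(4H,8aH)-dione | O=C1OC[C@]2(C)C=CC(=O)C[C@@H]2C1S(=O)(=O)c1ccccc1
F2 | step 14 | C8a-unsubstituted trimethylsilyl enol ether (C8–OSiMe3, C8=C8a–H; C4a vinyl trans to the C11 arm) | c1ccccc1COC[C@@]1(C)[C@H](C=C)C=C(O[Si](C)(C)C)C[C@H]1C
F3 | step 14 | C8a-monosubstituted propargyl ketone (C8a–H, CH2C≡CSiMe3; C8a unassigned) | c1ccccc1COC[C@@]1(C)[C@H](C=C)C(CC#C[Si](C)(C)C)C(=O)C[C@H]1C
F4 | step 14 | more substituted trimethylsilyl enol ether (C8–OSiMe3, C8=C8a–CH2C≡CSiMe3) | c1ccccc1COC[C@@]1(C)[C@H](C=C)C(CC#C[Si](C)(C)C)=C(O[Si](C)(C)C)C[C@H]1C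
F5 | step 23 | neopentyl triflate of 37 | FC(F)(F)S(=O)(=O)OC[C@@]1(C)[C@@H]2CCC(=O)[C@H](C)[C@@]2(C)CC[C@H]1C
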